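Atom numbering used throughout: lactone half C1–C10 with C14 on C10 and C15 on C4 (C2 is the lactone carbonyl, isopropyl on C7); cyclohexenyl half primed, ring C1′, C6′–C10′, C14′ on C10′, side chain C5′=C4′(C15′)–C3′(=O).

## The problem

The target joins two isopropyl-bearing units through one ester. Ring A (cyclohexane C1, C6–C10) is trans-fused at C1–C6 to ring B, the seven-membered lactone C1–C2(=O)–O–C15H2–C4(CO2H)=C5H–C6. The axial carbon C14 on C10 is acylated by an (E)-2-(hydroxymethyl)acrylic acid whose β-carbon C5′ sits on ring C, a 3-(hydroxymethyl)-6-isopropylcyclohex-2-enyl group. Six stereocentres must be set (C1, C6, C7, C10 contiguous in ring A; C6′, C7′ in ring C) together with the E geometry of C4′=C5′. In both halves the isopropyl carbon and its neighbour are trans, but ring C has the mirror-image spatial arrangement of ring A (6S,7R against 6′S,7′S), so each half needs its own enantiomer of a building block. C7 can direct C6 by anti addition to an enone, and the C6/C7 pair then fixes the chair in which C10 is attacked and in which C1 relaxes to the trans-fused, all-equatorial arrangement. Only the axial C10–C14 bond needs a kinetically controlled step. The fragile features are the tertiary β-hydroxy lactone (retro-aldol, dehydration), the allylic C15–O bond, the doubly allylic C6′–H beside the trisubstituted acrylate, three free hydroxyls and an acid; late steps must therefore be near neutral and the acrylic acid should not be turned into an acyl donor. The feature that allows a short route is ring B: at the enol-ether oxidation level of C2 the array O–C15H2–C4(CO2R)=C5H–C6–C1=C2H is a 2,5-dihydrooxepine, the [3,3] isomer of a cis-2-vinylcyclopropanecarbaldehyde whose three-membered ring C1–C6–C5 is fused to the C10 cyclohexanone.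

## Retrosynthesis

**26 to 25.** No skeletal bond is cut. The acid is masked as a 2-(trimethylsilyl)ethyl ester and the two primary alcohols of ring C as silyl ethers, so one fluoride treatment releases 26. Hydrogenolysis, zerovalent palladium and strong acid are avoided because of the alkenes, the allylic lactone and the tertiary alcohol.

**25 to 24 to 23.** The C2 carbonyl oxygen and the C1–H bond are removed, leading back through lactol 24 to enol ether 23. This is preferred over lactonisation of a seco acid because the C1=C2 enol ether is exactly what the key step delivers. The forward steps must hydrate the enol ether without ionising the tertiary allylic C10–OH and must oxidise a lactol in the presence of esters and silyl ethers. C1 is set by axial protonation and is also the thermodynamic epimer.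

**23 to 14 and 22.** The O–C14 bond is cut. Opening spiro-epoxide 14 with the carboxylate of 22 is chosen over acylation of a C10/C14 diol: it is convergent, 22 is never activated as an acyl donor (which would endanger C6′ and the alkene geometry), and the epoxide already carries the C10 configuration. The forward reaction must be an SN2 attack at the primary carbon under basic conditions.

**14 to 13.** The C10–C14 bond is cut (with the C14–O closure). A small sulfur ylide is the one-carbon nucleophile that attacks a cyclohexanone axially, which is the face the target demands; bulkier carbon nucleophiles would favour the equatorial bond. Ketone 13 has only the C6 and C7 stereocentres.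

**13 to 12 (key step).** The O–C15 bond is cut and the C1–C5 bond re-formed, giving vinylcyclopropane β-keto aldehyde 12. Lactonisation or ring-closing metathesis would require a separately built C1-formyl, C6-alkenyl cyclohexanone carrying both chains. The retro-Claisen shift instead forms ring B with all its carbons from a bicycle that one annulation provides. The forward reaction asks for the acrylate and formyl groups to be cis on the cyclopropane and for reaction through the formyl oxygen.

**12 to 6 and 10 (through 11).** The C6–C5 and C1–C5 bonds are cut: a Michael-initiated ring closure between formyl enone 6 and the sulfonium ylide derived from bromide 10 via salt 11. The addition must occur anti to the isopropyl group and the ring must close on carbon with the acrylate exo.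

**6 to 5 to 4 to 1 and 2 (through 3).** The C1–C2 bond is cut (hydroxymethylation of the enone, then oxidation), and ring A is opened to 3-methylbutanal 1 and but-3-en-2-one 2 by a catalytic asymmetric Michael addition and aldol condensation, which sets C7.

**10 to 7 and 8.** The ester C–O bond is cut to the commercial acid 7 and alcohol 8.

**22 to 21 to 20 to 19.** Both hydroxymethyl carbons (C10′–C14′ and C4′–C15′) are cut at once. Bis-electrophile 19 (enol triflate and α-bromoacrylate) takes two hydroxymethyl groups in one cross-coupling, and the bromine fixes the acrylate geometry beforehand.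

**19 to 18 to 17 to 16 to 1 and 2 (through 15).** C4′=C5′ is cut by a Wittig reaction on aldehyde 18. The aldehyde carbon comes from the vinyl group of 17. The C6′–C5′ bond comes from conjugate addition to (S)-cryptone 16 with capture of the enolate as the C10′ triflate, which fixes the C1′=C10′ double bond. Cryptone 16 arises like 4 but with the mirror-image catalyst.

## Roads not taken

Alternative 1: Ring A is cut at C10–C1 and C7–C6 by a retro-[4+2] to a furan and a maleate tethered through the C14 ester. In the forward sense 5-isopropylfurfuryl hydrogen maleate A1 would be heated to give the exo oxanorbornene lactone acid A2.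
- **Merits.** A1 is two trivial steps from commodity chemicals. One cycloaddition forms ring A with C1, C6, C7 and C10 related, and the C10–O and C14–O bonds are in place with the C10/C1 relationship locked by the tether. In that respect it is better than the chosen plan, which needs a separate face-selective epoxidation for C10.
- **Weak points.** The bridging oxygen at C7 must be removed with delivery of hydrogen to a hindered bridgehead. The C8=C9 double bond must be reduced. The maleate delivers C1 and C6 cis where the target is trans. Furan cycloadditions through ester tethers are sluggish and reversible. A2 is racemic unless resolved. Ring B with C4, C5 and C15 still has to be built from the C6 carboxyl over many steps.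
- **Comparison.** The chosen plan counters with absolute control from catalysis, no C–O bond to erase at C7, and ring B complete after one rearrangement.

Alternative 2: Ring C is cut at C6′–C7′, C8′–C9′ and C1′=C10′. In the forward sense 3-(4-methoxybenzyloxy)propanal A3 would add to (E)-3-methyl-1-nitrobut-1-ene A4 under secondary-amine catalysis, the nitronate would add to ethyl 2-(diethoxyphosphoryl)acrylate A5, and an intramolecular Horner–Wadsworth–Emmons reaction would close the nitrocyclohexene ester A6.
- **Merits.** One pot sets C6′ and C7′ in the correct series and places the C5′ oxygen and the C14′ carbon. As a ring construction it is at least as economical as steps 8 and 9 here.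
- **Weak points.** The C8′ nitro group is superfluous and its reductive removal from a secondary carbon is not trivial. The C14′ ester must be reduced and the C5′ ether unmasked and oxidised before the acrylate can be made. The scheme says nothing about rings A and B or the union, so it can only replace steps 8–10 of the present route.
- **Comparison.** The chosen plan offers the same two-step cryptone entry for both halves with mirror-image catalysts, no group to delete, and a triflate that takes C14′ in the same operation as C15′.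

Alternative 3: Ring B is cut at C2–O–C15 by a retro-Baeyer–Villiger step to the trans-fused β,γ-unsaturated decalone A7. In the forward sense a peracid or a Baeyer–Villiger monooxygenase would insert oxygen with migration of the allylic C15 methylene to give the protected lactone A8.
- **Merits.** All four ring-A stereocentres would be settled on a rigid decalin before the oxidation. The lactone would appear at the correct oxidation level with C1 already configured. Here the alternative is better: the chosen plan needs a hydration and an oxidation after fragment union and passes through an acid-labile vinyl epoxide.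
- **Weak points.** The secondary carbon C1 normally migrates in preference to a primary one, and C15 is allylic to an electron-poor enoate, so the regiochemistry is doubtful with a peracid and unpredictable with an enzyme. The tertiary β-hydroxy ketone may dehydrate under peracid conditions. A7 itself needs a synthesis at least as long as the route to 14.
- **Comparison.** The chosen plan fixes the O–C15 connection through the pericyclic array and not through migratory aptitudes, and its precursor is five steps from commodity materials.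

Key step: step 6

Assumption: the two halves are taken exactly as drawn, with opposite absolute sense at C6/C7 and C6′/C7′, so (R)-cryptone serves rings A/B and (S)-cryptone serves ring C.

## Route

Step 1
Reactants: 1 3-methylbutanal; 2 but-3-en-2-one
Product: 4 (4R)-4-(propan-2-yl)cyclohex-2-en-1-one, via keto aldehyde 3 (not isolated)
Conditions: (R)-2-[methoxy(diphenyl)methyl]pyrrolidine (5 mol %), ethyl 3,4-dihydroxybenzoate (20 mol %), neat, 4 °C; then LiOH·H2O (0.2 equiv), i-PrOH, rt
Reagents that add atoms: none
Why: Enamine-catalysed Michael addition of the aldehyde to the enone followed by intramolecular aldol condensation (Robinson-type annulation); the diphenyl(methoxy)methyl group of the (R)-catalyst shields one enamine face, so the new centre (C7) should form as R, and the aldol closure does not involve it.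

Step 2
Reactants: 4 (4R)-4-(propan-2-yl)cyclohex-2-en-1-one
Product: 5 (4R)-2-(hydroxymethyl)-4-(propan-2-yl)cyclohex-2-en-1-one
Conditions: aq. HCHO (37 %), DMAP (0.3 equiv), THF/H2O, rt
Reagents that add atoms: formaldehyde, C=O
Why: Morita–Baylis–Hillman hydroxymethylation: DMAP adds reversibly to C6, the enolate traps formaldehyde at C1 and the amine is expelled; C7 is not involved.

Step 3
Reactants: 5 (4R)-2-(hydroxymethyl)-4-(propan-2-yl)cyclohex-2-en-1-one
Product: 6 (3R)-6-oxo-3-(propan-2-yl)cyclohex-1-ene-1-carbaldehyde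
Conditions: Dess–Martin periodinane, CH2Cl2, 0 °C → rt; used crude
Reagents that add atoms: none
Why: Dess–Martin oxidation of a primary allylic alcohol under non-basic conditions; the product is a very electrophilic alkylidene 1,3-dicarbonyl and should be carried on at once.

Step 4
Reactants: 7 2-(bromomethyl)prop-2-enoic acid; 8 2-(trimethylsilyl)ethanol
Product: 10 2-(trimethylsilyl)ethyl 2-(bromomethyl)prop-2-enoate, via acid chloride 9 (not isolated)
Conditions: (COCl)2, DMF (cat.), CH2Cl2, 0 °C → rt; then 8, pyridine, CH2Cl2, 0 °C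
Reagents that add atoms: none
Why: Esterification through the acid chloride; no nucleophilic acylation catalyst is used, so the allylic bromide should survive.

Step 5
Reactants: 6 (3R)-6-oxo-3-(propan-2-yl)cyclohex-1-ene-1-carbaldehyde; 10 2-(trimethylsilyl)ethyl 2-(bromomethyl)prop-2-enoate
Product: 12 2-(trimethylsilyl)ethyl 2-[(1S,5R,6S,7S)-1-formyl-2-oxo-5-(propan-2-yl)bicyclo[4.1.0]heptan-7-yl]prop-2-enoate, via sulfonium bromide 11 (not isolated)
Conditions: 10, tetrahydrothiophene (1.1 equiv), MeCN, rt; then 6, Cs2CO3, MeCN, −20 → 0 °C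
Reagents that add atoms: none
Why: Sulfonium-ylide cyclopropanation (Michael-initiated ring closure): the allylic ylide adds through its sulfur-bearing carbon to C6 anti to the C7 isopropyl group, and the chelated enolate carbon C1 displaces tetrahydrothiophene at C5 (3-exo-tet). The acrylate should take the exo position, trans to both ring bonds and therefore cis to the formyl group; closure through the ring-ketone oxygen is geometrically impossible.

Step 6
Reactants: 12 2-(trimethylsilyl)ethyl 2-[(1S,5R,6S,7S)-1-formyl-2-oxo-5-(propan-2-yl)bicyclo[4.1.0]heptan-7-yl]prop-2-enoate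
Product: 13 2-(trimethylsilyl)ethyl (5aS,6R)-9-oxo-6-(propan-2-yl)-3,5a,6,7,8,9-hexahydro-2-benzoxepine-4-carboxylate
Conditions: PhMe (0.05 M), 60 °C
Reagents that add atoms: none
Why: Concerted [3,3] sigmatropic shift (retro-Claisen, an oxa-Cope rearrangement): through a boat-like array the formyl oxygen bonds to C15 while the C1–C5 cyclopropane bond breaks, giving the C1=C2 enol ether and the C4=C5 enoate. The closest known reaction type is the retro-Claisen rearrangement of 2-vinylcyclopropane-1,1-dicarbonyl compounds to 2,5-dihydrooxepines. Ring B closes by the pericyclic shift itself, the oxygen ending on the vinyl terminus (formally 7-endo), so there is no separate cyclisation and no choice of ring size. No stereocentre is created: C1 and C5 become trigonal, C6 and C7 are untouched, and the cis placement of C15 and C6 on C4=C5 is enforced by the cyclic array. The step needs the acrylate and formyl groups cis on the cyclopropane, which the exo orientation from step 5 provides. It also needs reaction through the formyl and not the ring-ketone oxygen, which is secured because the ketone pathway would give a bridgehead enol ether. Release of cyclopropane strain, the vinylogous ester formed with the C10 ketone and the trisubstituted enoate make the shift downhill, so mild heating in a non-polar solvent should suffice and should keep the ionic Cloke–Wilson route to a dihydrofuran out of play.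

Step 7
Reactants: 13 2-(trimethylsilyl)ethyl (5aS,6R)-9-oxo-6-(propan-2-yl)-3,5a,6,7,8,9-hexahydro-2-benzoxepine-4-carboxylate
Product: 14 2-(trimethylsilyl)ethyl (5aS,6R,9S)-6-(propan-2-yl)-5a,6,7,8-tetrahydro-3H-spiro[2-benzoxepine-9,2'-oxirane]-4-carboxylate
Conditions: Me3SI, KN(SiMe3)2, THF, −10 °C; then 13, −20 → 0 °C; used without chromatography
Reagents that add atoms: trimethylsulfonium iodide, C[S+](C)C.[I-]
Why: Corey–Chaykovsky epoxidation; 1,2-addition of dimethylsulfonium methylide to an α-alkoxymethylene ketone is the first stage of the Garst–Spencer furan annulation. The small ylide should attack C10 along the axial trajectory on the face syn to H6 and anti to the C6–C5 bond, giving the axial CH2 and equatorial oxygen (10S).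

Step 8
Reactants: 1 3-methylbutanal; 2 but-3-en-2-one
Product: 16 (4S)-4-(propan-2-yl)cyclohex-2-en-1-one, via keto aldehyde 15 (not isolated)
Conditions: (S)-2-[methoxy(diphenyl)methyl]pyrrolidine (5 mol %), ethyl 3,4-dihydroxybenzoate (20 mol %), neat, 4 °C; then LiOH·H2O (0.2 equiv), i-PrOH, rt
Reagents that add atoms: none
Why: The same enamine Michael addition and aldol condensation as step 1 with the mirror-image catalyst, which should set C7′ as S.

Step 9
Reactants: 16 (4S)-4-(propan-2-yl)cyclohex-2-en-1-one
Product: 17 (3S,4S)-3-ethenyl-4-(propan-2-yl)cyclohex-1-en-1-yl trifluoromethanesulfonate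
Conditions: CH2=CHMgBr, CuBr·SMe2 (20 mol %), THF, −78 → −40 °C; then 2-[N,N-bis(trifluoromethanesulfonyl)amino]-5-chloropyridine, −78 °C → rt
Reagents that add atoms: vinylmagnesium bromide, C=C[Mg]Br; 2-[N,N-bis(trifluoromethanesulfonyl)amino]-5-chloropyridine, O=S(=O)(N(c1ccc(Cl)cn1)S(=O)(=O)C(F)(F)F)C(F)(F)F
Why: Copper-catalysed conjugate addition anti to the C7′ isopropyl group sets C6′ (trans), and O-sulfonylation of the regiodefined enolate fixes the C1′=C10′ double bond.

Step 10
Reactants: 17 (3S,4S)-3-ethenyl-4-(propan-2-yl)cyclohex-1-en-1-yl trifluoromethanesulfonate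
Product: 18 (3S,4S)-3-formyl-4-(propan-2-yl)cyclohex-1-en-1-yl trifluoromethanesulfonate
Conditions: O3, CH2Cl2, −78 °C; then PPh3, −78 °C → rt
Reagents that add atoms: ozone, [O-][O+]=O
Why: Ozonolysis with reductive work-up; the monosubstituted vinyl group is far more electron-rich than the enol triflate double bond. The triflate also prevents the ring alkene from moving into conjugation with the new aldehyde, so C6′ can at worst re-equilibrate to the favoured trans isomer.

Step 11
Reactants: 18 (3S,4S)-3-formyl-4-(propan-2-yl)cyclohex-1-en-1-yl trifluoromethanesulfonate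
Product: 19 methyl (2Z)-2-bromo-3-[(1S,6S)-6-(propan-2-yl)-3-{[(trifluoromethyl)sulfonyl]oxy}cyclohex-2-en-1-yl]prop-2-enoate
Conditions: Ph3P=CHCO2Me, NBS, CH2Cl2, −20 °C; then 18, rt
Reagents that add atoms: methyl (triphenylphosphoranylidene)acetate, COC(=O)C=P(c1ccccc1)(c1ccccc1)c1ccccc1; N-bromosuccinimide, O=C1CCC(=O)N1Br
Why: Wittig olefination with the ester-stabilised α-bromo ylide formed in the flask; like other α-substituted stabilised ylides it should place the ester trans to the β-substituent (Z-bromoacrylate), and the neutral conditions spare C6′.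

Step 12
Reactants: 19 methyl (2Z)-2-bromo-3-[(1S,6S)-6-(propan-2-yl)-3-{[(trifluoromethyl)sulfonyl]oxy}cyclohex-2-en-1-yl]prop-2-enoate
Product: 20 methyl (2E)-2-(hydroxymethyl)-3-[(1S,6S)-3-(hydroxymethyl)-6-(propan-2-yl)cyclohex-2-en-1-yl]prop-2-enoate
Conditions: Bu3SnCH2OH (2.5 equiv), Pd(PPh3)4 (10 mol %), LiCl, 1,4-dioxane, 95 °C
Reagents that add atoms: (tributylstannyl)methanol, CCCC[Sn](CCCC)(CCCC)CO
Why: Twofold Migita–Kosugi–Stille hydroxymethylation: zerovalent palladium inserts into the C10′–OTf and C4′–Br bonds and the hydroxymethyl group is transferred from tin with retention, so the bromine cis to C6′ becomes the CH2OH cis to C6′ (E-acrylate).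

Step 13
Reactants: 20 methyl (2E)-2-(hydroxymethyl)-3-[(1S,6S)-3-(hydroxymethyl)-6-(propan-2-yl)cyclohex-2-en-1-yl]prop-2-enoate
Product: 21 methyl (2E)-2-{[(tert-butyldimethylsilyl)oxy]methyl}-3-[(1S,6S)-3-{[(tert-butyldimethylsilyl)oxy]methyl}-6-(propan-2-yl)cyclohex-2-en-1-yl]prop-2-enoate
Conditions: TBSCl, imidazole, DMF, 0 °C → rt
Reagents that add atoms: tert-butyldimethylsilyl chloride, CC(C)(C)[Si](C)(C)Cl
Why: Standard silylation of two primary alcohols, which keeps them out of the later lactol oxidation.

Step 14
Reactants: 21 methyl (2E)-2-{[(tert-butyldimethylsilyl)oxy]methyl}-3-[(1S,6S)-3-{[(tert-butyldimethylsilyl)oxy]methyl}-6-(propan-2-yl)cyclohex-2-en-1-yl]prop-2-enoate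
Product: 22 (2E)-2-{[(tert-butyldimethylsilyl)oxy]methyl}-3-[(1S,6S)-3-{[(tert-butyldimethylsilyl)oxy]methyl}-6-(propan-2-yl)cyclohex-2-en-1-yl]prop-2-enoic acid
Conditions: LiOH·H2O, THF/MeOH/H2O, 40 °C; then aq. HCl to pH 4, 0 °C
Reagents that add atoms: lithium hydroxide, [Li+].[OH-]
Why: Saponification of a methyl ester; primary TBS ethers tolerate aqueous LiOH, and hydroxide is too weak a base to deprotonate C6′.

Step 15
Reactants: 14 2-(trimethylsilyl)ethyl (5aS,6R,9S)-6-(propan-2-yl)-5a,6,7,8-tetrahydro-3H-spiro[2-benzoxepine-9,2'-oxirane]-4-carboxylate; 22 (2E)-2-{[(tert-butyldimethylsilyl)oxy]methyl}-3-[(1S,6S)-3-{[(tert-butyldimethylsilyl)oxy]methyl}-6-(propan-2-yl)cyclohex-2-en-1-yl]prop-2-enoic acid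
Product: 23 2-(trimethylsilyl)ethyl (5aS,6R,9S)-9-hydroxy-9-({[(2E)-2-{[(tert-butyldimethylsilyl)oxy]methyl}-3-[(1S,6S)-3-{[(tert-butyldimethylsilyl)oxy]methyl}-6-(propan-2-yl)cyclohex-2-en-1-yl]prop-2-enoyl]oxy}methyl)-6-(propan-2-yl)-3,5a,6,7,8,9-hexahydro-2-benzoxepine-4-carboxylate
Conditions: Cs2CO3, DMF, 70 °C
Reagents that add atoms: none
Why: SN2 opening of a 2,2-disubstituted epoxide at its primary carbon C14 by a cesium carboxylate; C10 is not touched and keeps its configuration, and the acid is never activated, so C6′ and the alkene geometry are not at risk.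

Step 16
Reactants: 23 2-(trimethylsilyl)ethyl (5aS,6R,9S)-9-hydroxy-9-({[(2E)-2-{[(tert-butyldimethylsilyl)oxy]methyl}-3-[(1S,6S)-3-{[(tert-butyldimethylsilyl)oxy]methyl}-6-(propan-2-yl)cyclohex-2-en-1-yl]prop-2-enoyl]oxy}methyl)-6-(propan-2-yl)-3,5a,6,7,8,9-hexahydro-2-benzoxepine-4-carboxylate
Product: 24 2-(trimethylsilyl)ethyl (5aS,6R,9S,9aS)-1,9-dihydroxy-9-({[(2E)-2-{[(tert-butyldimethylsilyl)oxy]methyl}-3-[(1S,6S)-3-{[(tert-butyldimethylsilyl)oxy]methyl}-6-(propan-2-yl)cyclohex-2-en-1-yl]prop-2-enoyl]oxy}methyl)-6-(propan-2-yl)-1,3,5a,6,7,8,9,9a-octahydro-2-benzoxepine-4-carboxylate (lactol, both C2 epimers)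
Conditions: PPTS (0.3 equiv), THF/H2O (4:1), 40 °C
Reagents that add atoms: water, O
Why: Acid-catalysed enol-ether hydration: rate-limiting protonation at C1 gives the C2 oxocarbenium ion, which water traps as the lactol. Axial protonation anti to the axial C14 group should give 1S, which is also the thermodynamic epimer (trans fusion, C2 equatorial) reachable through the open hydroxy aldehyde.

Step 17
Reactants: 24 the lactol from step 16
Product: 25 2-(trimethylsilyl)ethyl (5aS,6R,9S,9aS)-9-hydroxy-9-({[(2E)-2-{[(tert-butyldimethylsilyl)oxy]methyl}-3-[(1S,6S)-3-{[(tert-butyldimethylsilyl)oxy]methyl}-6-(propan-2-yl)cyclohex-2-en-1-yl]prop-2-enoyl]oxy}methyl)-1-oxo-6-(propan-2-yl)-1,3,5a,6,7,8,9,9a-octahydro-2-benzoxepine-4-carboxylate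
Conditions: Ag2CO3 on Celite, PhMe, 80 °C
Reagents that add atoms: none
Why: Fétizon oxidation: Ag2CO3 on Celite oxidises lactols much faster than other alcohols and tolerates silyl ethers, esters and the tertiary alcohol; no stereocentre is formed.

Step 18
Reactants: 25 the protected lactone from step 17
Product: 26 (5aS,6R,9S,9aS)-9-hydroxy-9-({[(2E)-2-(hydroxymethyl)-3-[(1S,6S)-3-(hydroxymethyl)-6-(propan-2-yl)cyclohex-2-en-1-yl]prop-2-enoyl]oxy}methyl)-1-oxo-6-(propan-2-yl)-1,3,5a,6,7,8,9,9a-octahydro-2-benzoxepine-4-carboxylic acid (CNP0361406.8)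
Conditions: TASF [tris(dimethylamino)sulfonium difluorotrimethylsilicate], DMF, 0 °C → rt; aq. NH4Cl
Reagents that add atoms: none
Why: Fluoride-induced global deprotection: the 2-(trimethylsilyl)ethyl ester fragments to the carboxylate, ethene and Me3SiF, and both TBS ethers are cleaved under the same nearly neutral conditions; no stereocentre is touched.

## Compound list

1 | 3-methylbutanal (isovaleraldehyde) | CC(C)CC=O | starting material
2 | but-3-en-2-one (methyl vinyl ketone) | CC(=O)C=C | starting material
3 | (2R)-5-oxo-2-(propan-2-yl)hexanal | CC(C)[C@H](C=O)CCC(C)=O | intermediate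
4 | (4R)-4-(propan-2-yl)cyclohex-2-en-1-one, (R)-cryptone | CC(C)[C@H]1CCC(=O)C=C1 | intermediate
5 | (4R)-2-(hydroxymethyl)-4-(propan-2-yl)cyclohex-2-en-1-one | CC(C)[C@H]1CCC(=O)C(CO)=C1 | intermediate
6 | (3R)-6-oxo-3-(propan-2-yl)cyclohex-1-ene-1-carbaldehyde | CC(C)[C@H]1CCC(=O)C(C=O)=C1 | intermediate
7 | 2-(bromomethyl)prop-2-enoic acid | C=C(CBr)C(=O)O | starting material
8 | 2-(trimethylsilyl)ethanol | C[Si](C)(C)CCO | starting material
9 | 2-(bromomethyl)prop-2-enoyl chloride | C=C(CBr)C(=O)Cl | intermediate
10 | 2-(trimethylsilyl)ethyl 2-(bromomethyl)prop-2-enoate | C=C(CBr)C(=O)OCC[Si](C)(C)C | intermediate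
11 | 1-[2-({2-(trimethylsilyl)ethoxy}carbonyl)prop-2-en-1-yl]thiolan-1-ium bromide | C=C(C[S+]1CCCC1)C(=O)OCC[Si](C)(C)C.[Br-] | intermediate
12 | 2-(trimethylsilyl)ethyl 2-[(1S,5R,6S,7S)-1-formyl-2-oxo-5-(propan-2-yl)bicyclo[4.1.0]heptan-7-yl]prop-2-enoate | CC(C)[C@H]1CCC(=O)[C@@]2(C=O)[C@@H]1[C@@H]2C(=C)C(=O)OCC[Si](C)(C)C | intermediate
13 | 2-(trimethylsilyl)ethyl (5aS,6R)-9-oxo-6-(propan-2-yl)-3,5a,6,7,8,9-hexahydro-2-benzoxepine-4-carboxylate | CC(C)[C@H]1CCC(=O)C2=COCC(C(=O)OCC[Si](C)(C)C)=C[C@H]12 | intermediate
14 | 2-(trimethylsilyl)ethyl (5aS,6R,9S)-6-(propan-2-yl)-5a,6,7,8-tetrahydro-3H-spiro[2-benzoxepine-9,2'-oxirane]-4-carboxylate | CC(C)[C@H]1CC[C@@]3(CO3)C2=COCC(C(=O)OCC[Si](C)(C)C)=C[C@H]12 | intermediate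
15 | (2S)-5-oxo-2-(propan-2-yl)hexanal | CC(C)[C@@H](C=O)CCC(C)=O | intermediate
16 | (4S)-4-(propan-2-yl)cyclohex-2-en-1-one, (S)-cryptone | CC(C)[C@@H]1CCC(=O)C=C1 | intermediate
17 | (3S,4S)-3-ethenyl-4-(propan-2-yl)cyclohex-1-en-1-yl trifluoromethanesulfonate | CC(C)[C@@H]1CCC(OS(=O)(=O)C(F)(F)F)=C[C@H]1C=C | intermediate
18 | (3S,4S)-3-formyl-4-(propan-2-yl)cyclohex-1-en-1-yl trifluoromethanesulfonate | CC(C)[C@@H]1CCC(OS(=O)(=O)C(F)(F)F)=C[C@H]1C=O | intermediate
19 | methyl (2Z)-2-bromo-3-[(1S,6S)-6-(propan-2-yl)-3-{[(trifluoromethyl)sulfonyl]oxy}cyclohex-2-en-1-yl]prop-2-enoate | CC(C)[C@@H]1CCC(OS(=O)(=O)C(F)(F)F)=C[C@H]1/C=C(\Br)C(=O)OC | intermediate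
20 | methyl (2E)-2-(hydroxymethyl)-3-[(1S,6S)-3-(hydroxymethyl)-6-(propan-2-yl)cyclohex-2-en-1-yl]prop-2-enoate | CC(C)[C@@H]1CCC(CO)=C[C@H]1/C=C(\CO)C(=O)OC | intermediate
21 | methyl (2E)-2-{[(tert-butyldimethylsilyl)oxy]methyl}-3-[(1S,6S)-3-{[(tert-butyldimethylsilyl)oxy]methyl}-6-(propan-2-yl)cyclohex-2-en-1-yl]prop-2-enoate | CC(C)[C@@H]1CCC(CO[Si](C)(C)C(C)(C)C)=C[C@H]1/C=C(\CO[Si](C)(C)C(C)(C)C)C(=O)OC | intermediate
22 | (2E)-2-{[(tert-butyldimethylsilyl)oxy]methyl}-3-[(1S,6S)-3-{[(tert-butyldimethylsilyl)oxy]methyl}-6-(propan-2-yl)cyclohex-2-en-1-yl]prop-2-enoic acid | CC(C)[C@@H]1CCC(CO[Si](C)(C)C(C)(C)C)=C[C@H]1/C=C(\CO[Si](C)(C)C(C)(C)C)C(=O)O | intermediate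
23 | enol-ether hydroxy ester: 2-(trimethylsilyl)ethyl (5aS,6R,9S)-9-hydroxy-9-(acyloxymethyl)-6-(propan-2-yl)-3,5a,6,7,8,9-hexahydro-2-benzoxepine-4-carboxylate, acyl = acyl group of 22 | CC(C)[C@H]1CC[C@@](O)(COC(=O)/C(=C/[C@@H]3C=C(CO[Si](C)(C)C(C)(C)C)CC[C@H]3C(C)C)CO[Si](C)(C)C(C)(C)C)C2=COCC(C(=O)OCC[Si](C)(C)C)=C[C@H]12 | intermediate
24 | lactol: (5aS,6R,9S,9aS)-1,9-dihydroxy-1,3,5a,6,7,8,9,9a-octahydro analogue of 23, both C2 epimers | CC(C)[C@H]1CC[C@@](O)(COC(=O)/C(=C/[C@@H]3C=C(CO[Si](C)(C)C(C)(C)C)CC[C@H]3C(C)C)CO[Si](C)(C)C(C)(C)C)[C@H]2C(O)OCC(C(=O)OCC[Si](C)(C)C)=C[C@H]12 | intermediate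
25 | protected target: 2-(trimethylsilyl)ethyl (5aS,6R,9S,9aS)-9-hydroxy-9-(acyloxymethyl)-1-oxo-6-(propan-2-yl)-1,3,5a,6,7,8,9,9a-octahydro-2-benzoxepine-4-carboxylate, acyl = acyl group of 22 | CC(C)[C@H]1CC[C@@](O)(COC(=O)/C(=C/[C@@H]3C=C(CO[Si](C)(C)C(C)(C)C)CC[C@H]3C(C)C)CO[Si](C)(C)C(C)(C)C)[C@H]2C(=O)OCC(C(=O)OCC[Si](C)(C)C)=C[C@H]12 | intermediate
26 | (5aS,6R,9S,9aS)-9-hydroxy-9-({[(2E)-2-(hydroxymethyl)-3-[(1S,6S)-3-(hydroxymethyl)-6-(propan-2-yl)cyclohex-2-en-1-yl]prop-2-enoyl]oxy}methyl)-1-oxo-6-(propan-2-yl)-1,3,5a,6,7,8,9,9a-octahydro-2-benzoxepine-4-carboxylic acid | CC(C)[C@H]1CC[C@@](O)(COC(=O)/C(=C/[C@@H]2C=C(CO)CC[C@H]2C(C)C)CO)[C@H]2C(=O)OCC(C(=O)O)=C[C@H]12 | target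

## Step count and risks

Total: 18 steps. Longest linear sequence: 11 steps (steps 8–14, then 15–18). The ring A/B branch is 10 steps (steps 1–3 and 5–7, then 15–18), and step 4 is a one-step side branch.

Steps least certain to work:

**Step 6 (key step).** The rearrangement may stall if part of the material carries the acrylate trans to the formyl group. That isomer must first epimerise by reversible heterolysis of the C1–C5 bond, and during this the zwitterion can close through oxygen at C5 (dihydrofuran formation) or oligomerise. The fallback sets out from 6 (using 10) and comes back at 13 by closing ring B at C4=C5 instead. Copper-catalysed addition of CH2=CHMgBr to 6 at −78 °C, anti to the isopropyl group, should give (3R,4R)-3-ethenyl-2-(hydroxymethylidene)-4-(propan-2-yl)cyclohexan-1-one F1. O-Alkylation of its enol with 10 (K2CO3, acetone) should give the (E)-alkoxymethylene ketone F2. Ring-closing metathesis of F2 with the second-generation Grubbs catalyst (H2IMes)(PCy3)Cl2Ru=CHPh between the C6 vinyl group and the acrylate methylene should deliver 13.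

**Step 5.** The Michael adduct may close through the formyl enolate oxygen and not through C1, or the ylide may attack the aldehyde, because the enolate is ambident and the aldehyde unhindered. The fallback sets out from 5 and comes back at 12, introducing the aldehyde only after the cyclopropane exists. Silylation of 5 (Et3SiCl, imidazole) gives the triethylsilyl ether F3. Cyclopropanation of F3 with 11 and Cs2CO3 can only proceed through a ketone enolate whose oxygen cannot reach C5, and should give the bicyclic silyl ether F4. HF·pyridine releases the primary alcohol F5, and Dess–Martin oxidation gives 12.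

**Step 7.** Enolisation toward C9 or conjugate addition to the C4=C5 enoate may outrun 1,2-addition, because the ketone is deactivated as a vinylogous ester; weak facial control would give the C10 epimer. The fallback sets out from 13 and comes back at 14 with a more nucleophilic, less basic one-carbon carbenoid. Chloromethyllithium (ICH2Cl, MeLi·LiBr, THF, −78 °C) should add irreversibly to the ketone along the same axial trajectory to give the chlorohydrin F6 as its lithium alkoxide, which closes to 14 on warming.

**Step 15.** Heterolysis of the C10–O bond of the alkoxy-substituted vinyl epoxide, assisted by the enol ether, may be faster than SN2 attack at C14 and would divert the carboxylate to C2 or destroy the epoxide. The fallback sets out from 13 and comes back at 25, forming the ester by acylation of a diol.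
- (4-Methoxybenzyloxy)methyllithium, from the corresponding tributylstannane and n-BuLi, adds to the C10 ketone to give the tertiary alcohol F7.
- Hydration and Ag2CO3 oxidation as in steps 16 and 17 give the lactol F8 and the lactone F9.
- DDQ removes the 4-methoxybenzyl group to give the diol F10.
- The primary hydroxyl of F10 is esterified with 22 (2-methyl-6-nitrobenzoic anhydride, DMAP, 0 °C) to give 25.

**Step 16.** Ionisation of the tertiary allylic C10 hydroxyl toward the alkoxy-allyl cation (a Stork–Danheiser-type transposition) may compete with protonation at C1, and prolonged acid may remove a TBS group. If the cis-fused C1 epimer appears it can be equilibrated through the lactone enolate after step 17. The fallback sets out from 23 and comes back at 26 without ever freeing the lactol. Capping the C10 hydroxyl (Me3SiOTf, 2,6-lutidine) gives the trimethylsilyl ether F11. Direct oxidation of the cyclic enol ether with pyridinium chlorochromate, [C5H5NH][CrO3Cl], buffered with NaOAc, gives the lactone F12. TASF then removes all four silicon groups to give 26.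

## Further compounds

F1 | step 6 | (3R,4R)-3-ethenyl-2-(hydroxymethylidene)-4-(propan-2-yl)cyclohexan-1-one | CC(C)[C@H]1CCC(=O)C(=CO)[C@@H]1C=C
F2 | step 6 | 2-(trimethylsilyl)ethyl 2-({(E)-[(2R,3R)-2-ethenyl-6-oxo-3-(propan-2-yl)cyclohexylidene]methoxy}methyl)prop-2-enoate | CC(C)[C@H]1CCC(=O)/C(=C/OCC(=C)C(=O)OCC[Si](C)(C)C)[C@@H]1C=C
F3 | step 5 | (4R)-4-(propan-2-yl)-2-{[(triethylsilyl)oxy]methyl}cyclohex-2-en-1-one | CC(C)[C@H]1CCC(=O)C(CO[Si](CC)(CC)CC)=C1
F4 | step 5 | 2-(trimethylsilyl)ethyl 2-[(1S,5R,6S,7S)-2-oxo-5-(propan-2-yl)-1-{[(triethylsilyl)oxy]methyl}bicyclo[4.1.0]heptan-7-yl]prop-2-enoate | CC(C)[C@H]1CCC(=O)[C@@]2(CO[Si](CC)(CC)CC)[C@@H]1[C@@H]2C(=C)C(=O)OCC[Si](C)(C)C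
F5 | step 5 | 2-(trimethylsilyl)ethyl 2-[(1S,5R,6S,7S)-1-(hydroxymethyl)-2-oxo-5-(propan-2-yl)bicyclo[4.1.0]heptan-7-yl]prop-2-enoate | CC(C)[C@H]1CCC(=O)[C@@]2(CO)[C@@H]1[C@@H]2C(=C)C(=O)OCC[Si](C)(C)C
F6 | step 7 | 2-(trimethylsilyl)ethyl (5aS,6R,9S)-9-(chloromethyl)-9-hydroxy-6-(propan-2-yl)-3,5a,6,7,8,9-hexahydro-2-benzoxepine-4-carboxylate | CC(C)[C@H]1CC[C@@](O)(CCl)C2=COCC(C(=O)OCC[Si](C)(C)C)=C[C@H]12
F7 | step 15 | 2-(trimethylsilyl)ethyl (5aS,6R,9S)-9-hydroxy-9-{[(4-methoxyphenyl)methoxy]methyl}-6-(propan-2-yl)-3,5a,6,7,8,9-hexahydro-2-benzoxepine-4-carboxylate | CC(C)[C@H]1CC[C@@](O)(COCc3ccc(OC)cc3)C2=COCC(C(=O)OCC[Si](C)(C)C)=C[C@H]12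
F8 | step 15 | 2-(trimethylsilyl)ethyl (5aS,6R,9S,9aS)-1,9-dihydroxy-9-{[(4-methoxyphenyl)methoxy]methyl}-6-(propan-2-yl)-1,3,5a,6,7,8,9,9a-octahydro-2-benzoxepine-4-carboxylate | CC(C)[C@H]1CC[C@@](O)(COCc3ccc(OC)cc3)[C@H]2C(O)OCC(C(=O)OCC[Si](C)(C)C)=C[C@H]12
F9 | step 15 | 2-(trimethylsilyl)ethyl (5aS,6R,9S,9aS)-9-hydroxy-9-{[(4-methoxyphenyl)methoxy]methyl}-1-oxo-6-(propan-2-yl)-1,3,5a,6,7,8,9,9a-octahydro-2-benzoxepine-4-carboxylate | CC(C)[C@H]1CC[C@@](O)(COCc3ccc(OC)cc3)[C@H]2C(=O)OCC(C(=O)OCC[Si](C)(C)C)=C[C@H]12
F10 | step 15 | 2-(trimethylsilyl)ethyl (5aS,6R,9S,9aS)-9-hydroxy-9-(hydroxymethyl)-1-oxo-6-(propan-2-yl)-1,3,5a,6,7,8,9,9a-octahydro-2-benzoxepine-4-carboxylate | CC(C)[C@H]1CC[C@@](O)(CO)[C@H]2C(=O)OCC(C(=O)OCC[Si](C)(C)C)=C[C@H]12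
F11 | step 16 | 9-O-trimethylsilyl ether of 23 | CC(C)[C@H]1CC[C@@](O[Si](C)(C)C)(COC(=O)/C(=C/[C@@H]3C=C(CO[Si](C)(C)C(C)(C)C)CC[C@H]3C(C)C)CO[Si](C)(C)C(C)(C)C)C2=COCC(C(=O)OCC[Si](C)(C)C)=C[C@H]12
F12 | step 16 | 9-O-trimethylsilyl ether of 25 | CC(C)[C@H]1CC[C@@](O[Si](C)(C)C)(COC(=O)/C(=C/[C@@H]3C=C(CO[Si](C)(C)C(C)(C)C)CC[C@H]3C(C)C)CO[Si](C)(C)C(C)(C)C)[C@H]2C(=O)OCC(C(=O)OCC[Si](C)(C)C)=C[C@H]12
A1 | alternative 1 | (2Z)-4-oxo-4-{[5-(propan-2-yl)furan-2-yl]methoxy}but-2-enoic acid (5-isopropylfurfuryl hydrogen maleate) | CC(C)c1ccc(COC(=O)/C=C\C(=O)O)o1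
A2 | alternative 1 | exo 7-oxanorbornene γ-lactone carboxylic acid from the intramolecular Diels–Alder reaction | CC(C)[C@@]12C=C[C@]3(COC(=O)[C@@H]3[C@@H]1C(=O)O)O2
A3 | alternative 2 | 3-[(4-methoxyphenyl)methoxy]propanal | COc1ccc(COCCC=O)cc1
A4 | alternative 2 | (1E)-3-methyl-1-nitrobut-1-ene | CC(C)/C=C/[N+](=O)[O-]
A5 | alternative 2 | ethyl 2-(diethoxyphosphoryl)prop-2-enoate | CCOC(=O)C(=C)P(=O)(OCC)OCC
A6 | alternative 2 | ethyl 3-{[(4-methoxyphenyl)methoxy]methyl}-4-(propan-2-yl)-5-nitrocyclohex-1-ene-1-carboxylate | CCOC(=O)C1=C[C@@H](COCc2ccc(OC)cc2)[C@H](C(C)C)[C@@H]([N+](=O)[O-])C1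
A7 | alternative 3 | trans-fused β,γ-unsaturated decalone with C2 ketone, C10 hydroxyl, C14 silyl ether and C4 ester | CC(C)[C@H]1CC[C@@](O)(CO[Si](C)(C)C(C)(C)C)[C@H]2C(=O)CC(C(=O)OCC[Si](C)(C)C)=C[C@H]12
A8 | alternative 3 | protected bicyclic lactone half | CC(C)[C@H]1CC[C@@](O)(CO[Si](C)(C)C(C)(C)C)[C@H]2C(=O)OCC(C(=O)OCC[Si](C)(C)C)=C[C@H]12
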